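**Main step.** The easy step comes first: in the winter run substrate stands at 0% by 1.00 h, so this step by itself promises the whole charge as target. Yet target reads 65.9% at that moment and keeps falling.

| flask | substrate | first nucleophile | second nucleophile | remark | time |
|---|---|---|---|---|---|
| winter | 20 mM | 1.8 equiv | 1.5 equiv | run made earlier |  |
| midnight | 20 mM | 0.90 equiv | 1.5 equiv | run made earlier |  |
| spring | 20 mM | 3.6 equiv | 1.5 equiv | run made earlier |  |
| theta | 20 mM | 1.80 equiv | 1.50 equiv (fed, over 4.0 h) | all else is in the flask from the start; the feed brings no volume worth counting | 20 h |
| gamma | 20 mM | 1.80 equiv | 1.50 equiv | everything together at the start | 20 h |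
| beta | 20 mM (fed, over 4.0 h) | 1.80 equiv | 1.50 equiv | all else is in the flask from the start; the feed brings no volume worth counting | 20 h |
| delta | 20 mM | 1.80 equiv | 1.50 equiv (in portions, 2, over 4.0 h) | first portion at the start, last at 4.0 h | 20 h |

| run | time / h | target / % | substrate / % |
|---|---|---|---|
| winter | 1.00 | 65.9 | 0 |
| winter | 3.00 | 46.6 | 0.1 |
| winter | 6.00 | 36.9 | 0.2 |
| winter | 8.00 | 33.9 | 0.5 |
| winter | 12.0 | 30.1 | 0.3 |
| midnight | 1.33 | 36.4 | 0.6 |
| midnight | 2.50 | 26.5 | 0.3 |
| midnight | 5.00 | 18.5 | 0 |
| midnight | 8.00 | 14.6 | 0.1 |
| midnight | 15.0 | 10.8 | 0.4 |
| spring | 3.00 | 68.4 | 0.1 |
| spring | 6.00 | 60.3 | 0 |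
| spring | 10.0 | 54.2 | 0 |
| spring | 12.0 | 52.1 | 0 |
| spring | 15.0 | 50.4 | 0 |

(readings scatter by 0.3 percentage points)

* the flask with the highest amount of target, in percent of the substrate charged ("all alike" if they lie within 1.5 percentage points) (theta / gamma / beta / delta / all alike)
* final target, as a percentage of the substrate charged, in theta
* final target, as a percentage of the substrate charged, in gamma
* final target, as a percentage of the substrate charged, in beta
* final target, as a percentage of the substrate charged, in delta



**Steady attack.** The second process is a loss of target, and first nucleophile protects against it: target in the spring run reads 50.4% at 15.0 h, more than the 10.8% of the midnight run at 15.0 h. Treated as pseudo-first-order, the loss takes its constant from the first two winter readings, 0.173 h⁻¹, and this leaves 2.45% at 20 h. But winter still reads 30.1% at 12.0 h, so the attack must weaken.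

**Fading attack.** As a third process, suppose that the attacker is second nucleophile and that it dies by a second-order route, so that its strength is taken to fall inversely with time. The first and last winter readings then give 0.315, the survival exponent: the relative rate of fall of target divided by the relative rate of fall of the attacker, a ratio from which hours have dropped out. It returns 46.6% for the winter reading of 46.6% at 3.00 h. Spring gives a smaller exponent, 0.190.

**Later birth.** With the charges of the winter run and second nucleophile present from the start, target born when the attacker has a given age is reckoned to survive as that age over the present time, raised to the exponent. Gamma, which repeats winter, comes to 25.6%. In beta, where substrate is fed at a steady rate, target is reckoned to be born on average at 2.00 h, which gives 48.4%, more than gamma. Theta and delta, where part of the second nucleophile goes in after the start, stay outside this reckoning.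

**The result.** The forecast names beta as the best flask, with 48% there, 26.3% in gamma, 18% in theta and 18.5% in delta, on the ground that “Feeding the substrate lets much of the agent die before the target appears”. The flasks give 47.6% in beta, 27.1% in gamma, 20.5% in theta and 21.0% in delta, so gamma stands 1.5 percentage points above the reckoning.

    substrate → intermediate (k = 7.07 h⁻¹)
    first nucleophile + intermediate ⇌ target (K = 901 L mol⁻¹, k = 9700 L mol⁻¹ h⁻¹)
    second nucleophile + intermediate → other capture product (k = 416 L mol⁻¹ h⁻¹)
    2 second nucleophile → homo dimer (k = 9.45 L mol⁻¹ h⁻¹)

**Richer neighbour.** A neighbouring flask repeats beta with 80 mM of substrate at the same equivalents, so its first nucleophile concentration is twice that of the spring run, and its second nucleophile concentration is 4.00 times that of the spring run. Doubling first nucleophile from winter to spring took the exponent as read from 0.315 to 0.190, so one more doubling at the same ratio, with the change in second nucleophile left out of this estimate, gives 0.114. With birth again at 2.00 h, survival comes to 76.9%. The neighbouring flask holds 78.7% of target at 20.0 h.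

The earlier runs and the new flask come from a simulation on assumed constants; scatter was added.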